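The 2,4-dihydroxyphenyl ketone is not obtained by acylating resorcinol; its benzene ring is assembled last. Ring carbons C1 (acyl-bearing) and C6 come from the triple bond of a terminal ynone, and C2–C5, with the oxygens on C2 and C4, from a methyl acetoacetate-derived bis(silyloxy) diene. A single cycloaddition–elimination forms C1–C2 and C5–C6, closes the six-membered ring and fixes the ortho/para oxygen pattern. The ynone partner already carries the (R)-quaternary carbon (methyl, vinyl), set by [Ir(cod)Cl]2/phosphoramidite-catalysed branched allylation, the E-trisubstituted alkene, and the prenyl ketone masked as a 1,3-dithiane, which is opened in the final step.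

Key step: step 14

Assumption: in step 8 the phosphoramidite antipode is taken to be the one that delivers malonate to the allyl face giving (S)-13, by analogy with E-configured 3,3-disubstituted allylic carbonates; the sense of induction would be confirmed on the first run, and the other ligand antipode is equally available.

Step 1
Reactants: 1 geraniol
Product: 2 geranyl tert-butyldimethylsilyl ether
Conditions: TBSCl, imidazole, CH2Cl2, 0 °C → rt
Reagents that add atoms: tert-butyldimethylsilyl chloride, CC(C)(C)[Si](C)(C)Cl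
Why: Imidazole-promoted silylation of the primary alcohol (silyl ether formation) is routine, and a silyl ether, unlike an ester, will not be attacked or deprotonated by the lithiated dithiane used in step 5.

Step 2
Reactants: 2 geranyl tert-butyldimethylsilyl ether
Product: 3 (2E,6E)-8-[(tert-butyldimethylsilyl)oxy]-2,6-dimethylocta-2,6-dien-1-ol
Conditions: SeO2 (cat.), t-BuOOH, salicylic acid (cat.), CH2Cl2, 0 °C → rt
Reagents that add atoms: tert-butyl hydroperoxide, CC(C)(C)OO; selenium dioxide, O=[Se]=O (catalytic oxygen carrier)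
Why: Riley-type allylic oxidation (ene reaction followed by [2,3]-sigmatropic shift) selects the E-methyl group of the more electron-rich terminal alkene, as is well established for O-protected geraniols, and conversion is stopped early to limit over-oxidation to the enal.

Step 3
Reactants: 3 (2E,6E)-8-[(tert-butyldimethylsilyl)oxy]-2,6-dimethylocta-2,6-dien-1-ol
Product: 4 {[(2E,6E)-8-bromo-3,7-dimethylocta-2,6-dien-1-yl]oxy}(tert-butyl)dimethylsilane
Conditions: CBr4, PPh3, CH2Cl2, −20 → 0 °C
Reagents that add atoms: carbon tetrabromide, BrC(Br)(Br)Br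
Why: The Appel reaction turns the primary allylic alcohol into the bromide under neutral conditions, without allylic transposition, alkene isomerisation or loss of the silyl ether.

Step 4
Reactants: 5 3-methylbut-2-enal (prenal)
Product: 6 2-(2-methylprop-1-en-1-yl)-1,3-dithiane
Conditions: HS(CH2)3SH, BF3·OEt2 (cat.), CH2Cl2, −20 → 0 °C
Reagents that add atoms: propane-1,3-dithiol, SCCCS
Why: Lewis-acid-catalysed dithioacetalisation of the aldehyde is fast at low temperature, and the two β-methyl groups of prenal disfavour competing conjugate addition of the thiol.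

Step 5
Reactants: 6 2-(2-methylprop-1-en-1-yl)-1,3-dithiane; 4 {[(2E,6E)-8-bromo-3,7-dimethylocta-2,6-dien-1-yl]oxy}(tert-butyl)dimethylsilane
Product: 8 tert-butyl{[(2E,6E)-3,7-dimethyl-8-[2-(2-methylprop-1-en-1-yl)-1,3-dithian-2-yl]octa-2,6-dien-1-yl]oxy}dimethylsilane, via lithiated dithiane 7 (not isolated)
Conditions: n-BuLi, THF, −78 → −25 °C; then 4, THF, −78 → −20 °C
Reagents that add atoms: none
Why: Corey–Seebach umpolung alkylation, in which the sulfur-stabilised allyl anion 7 attacks the primary allylic bromide by SN2 through its dithiane carbon (the γ-carbon is tertiary and hindered), so the C–C bond should form with both alkene geometries retained.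

Step 6
Reactants: 8 tert-butyl{[(2E,6E)-3,7-dimethyl-8-[2-(2-methylprop-1-en-1-yl)-1,3-dithian-2-yl]octa-2,6-dien-1-yl]oxy}dimethylsilane
Product: 9 (2E,6E)-3,7-dimethyl-8-[2-(2-methylprop-1-en-1-yl)-1,3-dithian-2-yl]octa-2,6-dien-1-ol
Conditions: Bu4NF, THF, 0 °C → rt
Reagents that add atoms: none
Why: Fluoride-induced desilylation, driven by the strong Si–F bond, should leave the thioacetal and the three alkenes untouched.

Step 7
Reactants: 9 (2E,6E)-3,7-dimethyl-8-[2-(2-methylprop-1-en-1-yl)-1,3-dithian-2-yl]octa-2,6-dien-1-ol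
Product: 10 (2E,6E)-3,7-dimethyl-8-[2-(2-methylprop-1-en-1-yl)-1,3-dithian-2-yl]octa-2,6-dien-1-yl methyl carbonate
Conditions: ClCO2Me, pyridine, CH2Cl2, 0 °C
Reagents that add atoms: methyl chloroformate, COC(=O)Cl
Why: O-Acylation with a chloroformate gives the allylic methyl carbonate, the standard leaving group for forming an allyl–iridium intermediate.

Step 8
Reactants: 10 (2E,6E)-3,7-dimethyl-8-[2-(2-methylprop-1-en-1-yl)-1,3-dithian-2-yl]octa-2,6-dien-1-yl methyl carbonate; 11 dimethyl malonate
Product: 13 dimethyl 2-[(3S,6E)-3,7-dimethyl-8-[2-(2-methylprop-1-en-1-yl)-1,3-dithian-2-yl]octa-1,6-dien-3-yl]propanedioate, via sodium dimethyl malonate 12 (not isolated)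
Conditions: 11 (2 equiv), NaN(SiMe3)2, ZnI2, THF, rt; then [Ir(cod)Cl]2 (2 mol%), BINOL-derived N-aryl phosphoramidite of Me-THQphos type (4.4 mol%), TBD (1,5,7-triazabicyclo[4.4.0]dec-5-ene, 10 mol%), 10, THF, rt
Reagents that add atoms: none
Why: Asymmetric allylic alkylation of Tsuji–Trost type, in which the [Ir(cod)Cl]2/phosphoramidite catalyst ionises the carbonate and the zinc-tempered malonate attacks the more substituted C3 terminus of the allyl intermediate on the face left open by the cyclometalated ligand, so the ligand antipode sets the (S)-quaternary centre while the E-geometry of C2=C3 fixes which of methyl and chain is syn; ZnI2 acts as a Lewis-acid additive and is not consumed.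

Step 9
Reactants: 13 dimethyl 2-[(3S,6E)-3,7-dimethyl-8-[2-(2-methylprop-1-en-1-yl)-1,3-dithian-2-yl]octa-1,6-dien-3-yl]propanedioate
Product: 14 methyl (3R,6E)-3-ethenyl-3,7-dimethyl-8-[2-(2-methylprop-1-en-1-yl)-1,3-dithian-2-yl]oct-6-enoate
Conditions: LiCl, H2O, DMSO, 140 °C
Reagents that add atoms: none
Why: Krapcho dealkoxycarbonylation (chloride attack on an ester methyl, loss of CO2, protonation) removes one ester under neutral conditions; the quaternary carbon bears no hydrogen and cannot epimerise, and its descriptor changes from S to R only because the side chain now ranks below vinyl.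

Step 10
Reactants: 14 methyl (3R,6E)-3-ethenyl-3,7-dimethyl-8-[2-(2-methylprop-1-en-1-yl)-1,3-dithian-2-yl]oct-6-enoate
Product: 15 (3R,6E)-3-ethenyl-N-methoxy-N,3,7-trimethyl-8-[2-(2-methylprop-1-en-1-yl)-1,3-dithian-2-yl]oct-6-enamide
Conditions: MeNH(OMe)·HCl, i-PrMgCl, THF, −20 → 0 °C
Reagents that add atoms: N,O-dimethylhydroxylamine hydrochloride, CNOC.Cl
Why: Weinreb amide formation by aminolysis of the ester with the magnesium amide generated from MeNH(OMe)·HCl and i-PrMgCl should proceed below 0 °C and is compatible with the thioacetal and the alkenes.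

Step 11
Reactants: 15 (3R,6E)-3-ethenyl-N-methoxy-N,3,7-trimethyl-8-[2-(2-methylprop-1-en-1-yl)-1,3-dithian-2-yl]oct-6-enamide
Product: 17 (5R,8E)-5-ethenyl-5,9-dimethyl-10-[2-(2-methylprop-1-en-1-yl)-1,3-dithian-2-yl]dec-8-en-1-yn-3-one, via magnesium hemiaminal chelate 16 (not isolated)
Conditions: HC≡CMgBr (3 equiv), THF, 0 °C → rt; inverse quench into aq. NaHSO4, 0 °C
Reagents that add atoms: ethynylmagnesium bromide, C#C[Mg]Br
Why: Weinreb ketone synthesis, in which the five-membered magnesium chelate 16 resists a second addition and releases the ynone only on quench, while inverse addition into cold aqueous NaHSO4 protonates the liberated amine before it can add to the ynone in conjugate fashion.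

Step 12
Reactants: 18 methyl acetoacetate
Product: 19 methyl 3-[(trimethylsilyl)oxy]but-2-enoate (E/Z mixture)
Conditions: Me3SiCl, Et3N, hexane, rt
Reagents that add atoms: chlorotrimethylsilane, C[Si](C)(C)Cl
Why: O-Silylation of the enol form of the β-keto ester (silyl enol ether formation) is the standard first stage in preparing 1,3-bis(silyloxy) dienes.

Step 13
Reactants: 19 methyl 3-[(trimethylsilyl)oxy]but-2-enoate
Product: 21 1-methoxy-1,3-bis[(trimethylsilyl)oxy]buta-1,3-diene (E/Z mixture), via lithium dienolate 20 (not isolated)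
Conditions: LiN(i-Pr)2, THF, −78 °C; then Me3SiCl, −78 → 0 °C; filtration under argon, used without chromatography
Reagents that add atoms: chlorotrimethylsilane, C[Si](C)(C)Cl
Why: Kinetic γ-deprotonation of the vinylogous ester and O-silylation of the resulting dienolate 20 (silyl ketene acetal formation) should give the electron-rich diene, whose alkene geometry is irrelevant because it is lost on aromatisation.

Step 14
Reactants: 17 (5R,8E)-5-ethenyl-5,9-dimethyl-10-[2-(2-methylprop-1-en-1-yl)-1,3-dithian-2-yl]dec-8-en-1-yn-3-one; 21 1-methoxy-1,3-bis[(trimethylsilyl)oxy]buta-1,3-diene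
Product: 24 (3R,6E)-1-(2,4-dihydroxyphenyl)-3-ethenyl-3,7-dimethyl-8-[2-(2-methylprop-1-en-1-yl)-1,3-dithian-2-yl]oct-6-en-1-one, via cyclohexadiene cycloadduct 22 (not isolated), via bis-silyl aryl ether 23 (not isolated)
Conditions: 21 (2 equiv), toluene, −20 °C → rt; then 0.5 M HCl, THF, 0 °C
Reagents that add atoms: none
Why: The unsubstituted C4 terminus of diene 21 (largest HOMO coefficient) bonds to the terminal β-carbon of ynone 17 and the ketene-acetal carbon bonds to the α-carbon, either in a concerted normal-electron-demand Diels–Alder reaction or by Michael addition followed by ring closure, both leading to 1,4-cyclohexadiene 22; 1,4-elimination of methanol from its ketal carbon then gives arene 23, and dilute acid removes the two trimethylsilyl groups. The closest known reaction type is the Diels–Alder/aromatisation of 1,3-dioxygenated silyloxy dienes of the vinylketene acetal class with acetylenic ketones and esters. The benzene ring is closed by intermolecular [4+2] annulation, four carbons from the diene and two from the alkyne, the second bond (C1–C2) completing a six-membered ring in the stepwise variant. No lasting stereocentre is created, since the ketal carbon of 22 is destroyed on aromatisation and the (R)-quaternary carbon, which has no acidic hydrogen, is a spectator. The step needs regioselectivity (oxygens ortho and para to the acyl group), which the polarisation of both partners secures, and chemoselectivity, which is secured because the terminal ynone is the only electron-poor π-system while the vinyl group, the two trisubstituted alkenes and the thioacetal are inert in the absence of a Lewis acid.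

Step 15
Reactants: 24 (3R,6E)-1-(2,4-dihydroxyphenyl)-3-ethenyl-3,7-dimethyl-8-[2-(2-methylprop-1-en-1-yl)-1,3-dithian-2-yl]oct-6-en-1-one
Product: 25 (3R,6E)-1-(2,4-dihydroxyphenyl)-3-ethenyl-3,7,11-trimethyldodeca-6,10-diene-1,9-dione (target)
Conditions: Hg(ClO4)2·3H2O (2.2 equiv), CaCO3, THF–H2O (5:1), 0 °C, 10 min
Reagents that add atoms: water, O
Why: Thiophilic metal-assisted thioacetal hydrolysis, in which divalent mercury should bind the two soft sulfur atoms far faster than it attacks the alkenes or the hydrogen-bonded acylresorcinol, water captures the allyl-stabilised thionium ion, and CaCO3 neutralises the acid released so that the C6=C7 alkene does not migrate into conjugation.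

Compound list
1 | geraniol, (2E)-3,7-dimethylocta-2,6-dien-1-ol | CC(C)=CCC/C(C)=C/CO | starting material
2 | tert-butyl{[(2E)-3,7-dimethylocta-2,6-dien-1-yl]oxy}dimethylsilane | CC(C)=CCC/C(C)=C/CO[Si](C)(C)C(C)(C)C | intermediate
3 | (2E,6E)-8-[(tert-butyldimethylsilyl)oxy]-2,6-dimethylocta-2,6-dien-1-ol | OC/C(C)=C/CC/C(C)=C/CO[Si](C)(C)C(C)(C)C | intermediate
4 | {[(2E,6E)-8-bromo-3,7-dimethylocta-2,6-dien-1-yl]oxy}(tert-butyl)dimethylsilane | BrC/C(C)=C/CC/C(C)=C/CO[Si](C)(C)C(C)(C)C | intermediate
5 | 3-methylbut-2-enal (prenal) | CC(C)=CC=O | starting material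
6 | 2-(2-methylprop-1-en-1-yl)-1,3-dithiane | CC(C)=CC1SCCCS1 | intermediate
7 | 2-lithio-2-(2-methylprop-1-en-1-yl)-1,3-dithiane | [Li]C1(SCCCS1)C=C(C)C | intermediate
8 | tert-butyl{[(2E,6E)-3,7-dimethyl-8-[2-(2-methylprop-1-en-1-yl)-1,3-dithian-2-yl]octa-2,6-dien-1-yl]oxy}dimethylsilane | CC(C)=CC1(SCCCS1)C/C(C)=C/CC/C(C)=C/CO[Si](C)(C)C(C)(C)C | intermediate
9 | (2E,6E)-3,7-dimethyl-8-[2-(2-methylprop-1-en-1-yl)-1,3-dithian-2-yl]octa-2,6-dien-1-ol | CC(C)=CC1(SCCCS1)C/C(C)=C/CC/C(C)=C/CO | intermediate
10 | (2E,6E)-3,7-dimethyl-8-[2-(2-methylprop-1-en-1-yl)-1,3-dithian-2-yl]octa-2,6-dien-1-yl methyl carbonate | CC(C)=CC1(SCCCS1)C/C(C)=C/CC/C(C)=C/COC(=O)OC | intermediate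
11 | dimethyl malonate | COC(=O)CC(=O)OC | starting material
12 | sodium dimethyl malonate (enolate, zinc-associated in the presence of ZnI2) | [Na+].COC(=O)[CH-]C(=O)OC | intermediate
13 | dimethyl 2-[(3S,6E)-3,7-dimethyl-8-[2-(2-methylprop-1-en-1-yl)-1,3-dithian-2-yl]octa-1,6-dien-3-yl]propanedioate | C=C[C@](C)(CC/C=C(\C)CC1(SCCCS1)C=C(C)C)C(C(=O)OC)C(=O)OC | intermediate
14 | methyl (3R,6E)-3-ethenyl-3,7-dimethyl-8-[2-(2-methylprop-1-en-1-yl)-1,3-dithian-2-yl]oct-6-enoate | C=C[C@](C)(CC/C=C(\C)CC1(SCCCS1)C=C(C)C)CC(=O)OC | intermediate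
15 | (3R,6E)-3-ethenyl-N-methoxy-N,3,7-trimethyl-8-[2-(2-methylprop-1-en-1-yl)-1,3-dithian-2-yl]oct-6-enamide | C=C[C@](C)(CC/C=C(\C)CC1(SCCCS1)C=C(C)C)CC(=O)N(C)OC | intermediate
16 | bromomagnesium (5R,8E)-5-ethenyl-3-[methoxy(methyl)amino]-5,9-dimethyl-10-[2-(2-methylprop-1-en-1-yl)-1,3-dithian-2-yl]dec-8-en-1-yn-3-olate (chelate, epimeric at C3) | C=C[C@](C)(CC/C=C(\C)CC1(SCCCS1)C=C(C)C)CC(O[Mg]Br)(C#C)N(C)OC | intermediate
17 | (5R,8E)-5-ethenyl-5,9-dimethyl-10-[2-(2-methylprop-1-en-1-yl)-1,3-dithian-2-yl]dec-8-en-1-yn-3-one | C=C[C@](C)(CC/C=C(\C)CC1(SCCCS1)C=C(C)C)CC(=O)C#C | intermediate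
18 | methyl acetoacetate | COC(=O)CC(C)=O | starting material
19 | methyl 3-[(trimethylsilyl)oxy]but-2-enoate (E/Z mixture) | COC(=O)C=C(C)O[Si](C)(C)C | intermediate
20 | lithium 1-methoxy-3-[(trimethylsilyl)oxy]buta-1,3-dien-1-olate | C=C(O[Si](C)(C)C)C=C(OC)O[Li] | intermediate
21 | 1-methoxy-1,3-bis[(trimethylsilyl)oxy]buta-1,3-diene (E/Z mixture) | COC(O[Si](C)(C)C)=CC(=C)O[Si](C)(C)C | intermediate
22 | (3R,6E)-3-ethenyl-1-{6-methoxy-4,6-bis[(trimethylsilyl)oxy]cyclohexa-1,4-dien-1-yl}-3,7-dimethyl-8-[2-(2-methylprop-1-en-1-yl)-1,3-dithian-2-yl]oct-6-en-1-one (epimeric at the ketal carbon) | C=C[C@](C)(CC/C=C(\C)CC1(SCCCS1)C=C(C)C)CC(=O)C2=CCC(O[Si](C)(C)C)=CC2(OC)O[Si](C)(C)C | intermediate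
23 | (3R,6E)-1-{2,4-bis[(trimethylsilyl)oxy]phenyl}-3-ethenyl-3,7-dimethyl-8-[2-(2-methylprop-1-en-1-yl)-1,3-dithian-2-yl]oct-6-en-1-one | C=C[C@](C)(CC/C=C(\C)CC1(SCCCS1)C=C(C)C)CC(=O)c2ccc(O[Si](C)(C)C)cc2O[Si](C)(C)C | intermediate
24 | (3R,6E)-1-(2,4-dihydroxyphenyl)-3-ethenyl-3,7-dimethyl-8-[2-(2-methylprop-1-en-1-yl)-1,3-dithian-2-yl]oct-6-en-1-one | C=C[C@](C)(CC/C=C(\C)CC1(SCCCS1)C=C(C)C)CC(=O)c2ccc(O)cc2O | intermediate
25 | (3R,6E)-1-(2,4-dihydroxyphenyl)-3-ethenyl-3,7,11-trimethyldodeca-6,10-diene-1,9-dione | C=C[C@](C)(CC/C=C(\C)CC(=O)C=C(C)C)CC(=O)c1ccc(O)cc1O | target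

Total step count: 15.
Longest linear sequence: 12 steps (steps 1, 2, 3, 5, 6, 7, 8, 9, 10, 11, 14, 15).

Steps most likely to fail

Step 8. The thioacetal sulfur atoms may inhibit the [Ir(cod)Cl]2/phosphoramidite catalyst, the malonate may attack the unsubstituted allyl terminus, or syn/anti isomerisation of the allyl intermediate may erode enantiomeric purity. The fallback sets out from alcohol 9 and builds the quaternary carbon without a metal catalyst. Heating 9 with MeC(OMe)3 and catalytic propionic acid at about 120 °C (Johnson–Claisen rearrangement) should give racemic methyl (6E)-3-ethenyl-3,7-dimethyl-8-[2-(2-methylprop-1-en-1-yl)-1,3-dithian-2-yl]oct-6-enoate F1. The enantiomers of F1 would be separated by preparative chromatography on a chiral stationary phase, and the (3R)-enantiomer is compound 14, where the route is rejoined. This bypasses steps 7 to 9 at the cost of discarding half of the material.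

Step 14. The terminal ynone may oligomerise, the moisture-sensitive diene may hydrolyse before it adds, or the cycloadduct may aromatise incompletely. The fallback sets out from Weinreb amide 15 and introduces the arene preformed. Commercial 4-bromoresorcinol would be protected (MOMCl, i-Pr2NEt, CH2Cl2) as 1-bromo-2,4-bis(methoxymethoxy)benzene F2. Bromine–lithium exchange (n-BuLi, THF, −78 °C) would give 2,4-bis(methoxymethoxy)phenyllithium F3, which adds to 15 to give (3R,6E)-1-[2,4-bis(methoxymethoxy)phenyl]-3-ethenyl-3,7-dimethyl-8-[2-(2-methylprop-1-en-1-yl)-1,3-dithian-2-yl]oct-6-en-1-one F4. Acid methanolysis of the two acetals (cat. HCl, MeOH, 40 °C), with the ketone still masked as the dithiane, returns the route at compound 24.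

Step 15. Divalent mercury may mercurate the electron-rich resorcinol ring or oxymercurate the alkenes, and the C6=C7 double bond may migrate into conjugation with the newly freed ketone. The fallback sets out from 24 and avoids both free phenols and heavy metal. Silylation (TBSCl, imidazole, DMF) should give (3R,6E)-1-{2,4-bis[(tert-butyldimethylsilyl)oxy]phenyl}-3-ethenyl-3,7-dimethyl-8-[2-(2-methylprop-1-en-1-yl)-1,3-dithian-2-yl]oct-6-en-1-one F5. S-Methylation and hydrolysis of the thioacetal (MeI, CaCO3, MeCN–H2O, 40 °C) would give (3R,6E)-1-{2,4-bis[(tert-butyldimethylsilyl)oxy]phenyl}-3-ethenyl-3,7,11-trimethyldodeca-6,10-diene-1,9-dione F6. The aryl silyl ethers would then be cleaved with Et3N·3HF in THF at 0 °C, a weakly acidic fluoride source under which the β,γ-alkene should stay in place, to reach target 25.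

Further compounds
F1 | step 8 | racemic methyl (6E)-3-ethenyl-3,7-dimethyl-8-[2-(2-methylprop-1-en-1-yl)-1,3-dithian-2-yl]oct-6-enoate | C=CC(C)(CC/C=C(\C)CC1(SCCCS1)C=C(C)C)CC(=O)OC
F2 | step 14 | 1-bromo-2,4-bis(methoxymethoxy)benzene | COCOc1ccc(Br)c(OCOC)c1
F3 | step 14 | 2,4-bis(methoxymethoxy)phenyllithium | [Li]c1ccc(OCOC)cc1OCOC
F4 | step 14 | (3R,6E)-1-[2,4-bis(methoxymethoxy)phenyl]-3-ethenyl-3,7-dimethyl-8-[2-(2-methylprop-1-en-1-yl)-1,3-dithian-2-yl]oct-6-en-1-one | C=C[C@](C)(CC/C=C(\C)CC1(SCCCS1)C=C(C)C)CC(=O)c2ccc(OCOC)cc2OCOC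
F5 | step 15 | (3R,6E)-1-{2,4-bis[(tert-butyldimethylsilyl)oxy]phenyl}-3-ethenyl-3,7-dimethyl-8-[2-(2-methylprop-1-en-1-yl)-1,3-dithian-2-yl]oct-6-en-1-one | C=C[C@](C)(CC/C=C(\C)CC1(SCCCS1)C=C(C)C)CC(=O)c2ccc(O[Si](C)(C)C(C)(C)C)cc2O[Si](C)(C)C(C)(C)C
F6 | step 15 | (3R,6E)-1-{2,4-bis[(tert-butyldimethylsilyl)oxy]phenyl}-3-ethenyl-3,7,11-trimethyldodeca-6,10-diene-1,9-dione | C=C[C@](C)(CC/C=C(\C)CC(=O)C=C(C)C)CC(=O)c1ccc(O[Si](C)(C)C(C)(C)C)cc1O[Si](C)(C)C(C)(C)C
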